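The lactone (ring D) carries three contiguous carbons: C-α next to the carbonyl, C-β, and the benzylic carbinol carbon attached to ring E. Their polarity (nucleophilic C-α, electrophilic carbinol carbon) is that of an aryl-donor, dicarbonyl-acceptor cyclopropane fused to ring D, so the route rests on a temporary C-α–carbinol-carbon bond. Step 5, an intramolecular copper-carbene (2+1) addition, closes ring D and the cyclopropane at once and fixes C-β, the benzylic carbon and the ring fusion in one enantiomer. Its precursor is the methyl (E)-cinnamyl diazomalonate made from coniferyl aldehyde, with the ring-E phenol masked as a pivalate. Invertive benzyl alcohol opening, C-α benzylation with an enantiopure dihydrobenzofuran bromide and demethoxycarbonylation finish the skeleton.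

Key step: step 5

Ring letters: A = guaiacyl ring on C-2 of the dihydrobenzofuran, B = benzo ring, C = dihydrofuran ring, D = lactone, E = guaiacyl ring on the carbinol carbon.

Assumption: the sense of induction of Rh2(R-PTTL)4 in step 10 is assigned by analogy with related substrates; if a first run shows the opposite sense, the mirror-image catalyst, also available, is used. Of the ligand antipodes, both available, step 5 uses the one that gives the configuration drawn, as checked in a first run.

**Route**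

Step 1
Reactants: 1 coniferyl aldehyde [(E)-3-(4-hydroxy-3-methoxyphenyl)prop-2-enal]
Product: 2 (E)-2-methoxy-4-(3-oxoprop-1-en-1-yl)phenyl pivalate
Conditions: PivCl, Et3N, DMAP (cat.), CH2Cl2, 0 °C → rt
Reagents that add atoms: pivaloyl chloride, CC(C)(C)C(=O)Cl
Why: DMAP-catalysed O-acylation of the only hydroxyl group (the phenol) should be clean, the enal is inert, and the acyl group makes ring E electron-poorer for steps 5 and 6.

Step 2
Reactants: 2 (E)-2-methoxy-4-(3-oxoprop-1-en-1-yl)phenyl pivalate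
Product: 3 (E)-4-(3-hydroxyprop-1-en-1-yl)-2-methoxyphenyl pivalate
Conditions: NaBH4, CeCl3·7H2O, MeOH, 0 °C
Reagents that add atoms: none
Why: Luche reduction delivers hydride 1,2 to the enal and is too mild and too short to touch the hindered aryl pivalate or the (E)-alkene.

Step 3
Reactants: 3 (E)-4-(3-hydroxyprop-1-en-1-yl)-2-methoxyphenyl pivalate; 4 methyl malonyl chloride
Product: 5 (E)-3-(3-methoxy-4-pivaloyloxyphenyl)allyl methyl malonate
Conditions: pyridine, CH2Cl2, 0 °C
Reagents that add atoms: methyl malonyl chloride (4), COC(=O)CC(=O)Cl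
Why: Acylation of a primary allylic alcohol by an acid chloride with pyridine as base is routine, and the low temperature suppresses ketene formation from the malonyl chloride.

Step 4
Reactants: 5 (E)-3-(3-methoxy-4-pivaloyloxyphenyl)allyl methyl malonate; 6 4-acetamidobenzenesulfonyl azide
Product: 7 (E)-3-(3-methoxy-4-pivaloyloxyphenyl)allyl methyl 2-diazomalonate
Conditions: Et3N, MeCN, 0 °C → rt
Reagents that add atoms: 4-acetamidobenzenesulfonyl azide (6), CC(=O)Nc1ccc(cc1)S(=O)(=O)N=[N+]=[N-]
Why: Regitz diazo transfer works on the malonate CH2 with triethylamine alone, and neither the aryl pivalate nor the cinnamyl ester reacts with the sulfonyl azide.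

Step 5
Reactants: 7 (E)-3-(3-methoxy-4-pivaloyloxyphenyl)allyl methyl 2-diazomalonate
Product: 8 methyl (1S,5R,6S)-6-(3-methoxy-4-pivaloyloxyphenyl)-2-oxo-3-oxabicyclo[3.1.0]hexane-1-carboxylate (aryl exo)
Conditions: Cu(MeCN)4PF6 (5 mol%), chiral 2,2'-isopropylidenebis(4-tert-butyl-2-oxazoline) (6 mol%, enantiomer chosen for the configuration of 8), ClCH2CH2Cl, 65 °C, 7 added over 10 h
Reagents that add atoms: none
Why: The cationic monovalent copper–bis(oxazoline) complex takes up diazo ester 7, loses N2 and forms an electrophilic copper carbene, which adds to the tethered (E)-alkene in one concerted, asynchronous (2+1) step. The closest known reaction type is the copper–bis(oxazoline)-catalysed intramolecular cyclopropanation of allylic diazomalonates and diazoacetates to 3-oxabicyclo[3.1.0]hexan-2-ones. Ring D closes in a 5-exo mode when the carbene carbon bonds to the alkene carbon nearer the ester oxygen (the future C-β), and the cyclopropane closes in a 3-exo mode through the second bond to the benzylic carbon. C-β is set by the ligand, which decides the alkene face that meets the carbene; the benzylic carbon follows stereospecifically from the (E)-geometry (aryl exo, trans to the lactone CH2); the quaternary C-α is fixed by the three-atom ester tether, which allows only the cis ring fusion. The step needs enantioface selectivity and chemoselectivity over carbene dimerisation and allylic C–H insertion, which the bulky tert-butyl ligand, the non-coordinating PF6 counter-ion and slow addition should provide, while the (E)-alkene and the short tether in the substrate secure the diastereoselectivity and the pivalate keeps the product from ionising at the benzylic carbon under the copper Lewis acid.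

Step 6
Reactants: 8 methyl (1S,5R,6S)-6-(3-methoxy-4-pivaloyloxyphenyl)-2-oxo-3-oxabicyclo[3.1.0]hexane-1-carboxylate
Product: 9 methyl (3S,4R)-4-[(R)-benzyloxy(3-methoxy-4-pivaloyloxyphenyl)methyl]-2-oxooxolane-3-carboxylate
Conditions: BnOH (3 equiv), Sc(OTf)3 (10 mol%), 4 Å molecular sieves, CH2Cl2, 0 °C → rt
Reagents that add atoms: benzyl alcohol, OCc1ccccc1
Why: In this Lewis-acid-catalysed nucleophilic ring opening of a donor–acceptor cyclopropane, Sc(OTf)3 chelates the two carbonyl groups and benzyl alcohol attacks the benzylic carbon anti to the breaking bond to C-α (SN2-like, inversion), which sets the (R)-ether, leaves C-β untouched and turns C-α into an epimerisable malonate-type centre.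

Step 7
Reactants: 10 5-iodovanillin (4-hydroxy-3-iodo-5-methoxybenzaldehyde); 11 4-(benzyloxy)-3-methoxybenzyl alcohol
Product: 12 4-{[4-(benzyloxy)-3-methoxyphenyl]methoxy}-3-iodo-5-methoxybenzaldehyde
Conditions: PPh3, DIAD, THF, 0 °C → rt
Reagents that add atoms: none
Why: In this Mitsunobu etherification the acidic phenol is a good pronucleophile for the oxyphosphonium salt of the primary benzylic alcohol, and aldehyde and aryl iodide are inert.

Step 8
Reactants: 12 4-{[4-(benzyloxy)-3-methoxyphenyl]methoxy}-3-iodo-5-methoxybenzaldehyde; 13 ethyl diazoacetate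
Product: 14 ethyl 2-(2-{[4-(benzyloxy)-3-methoxyphenyl]methoxy}-5-formyl-3-methoxyphenyl)-2-diazoacetate
Conditions: Pd(PPh3)4 (5 mol%), Ag2CO3 (0.5 equiv), Et3N, toluene, rt
Reagents that add atoms: ethyl diazoacetate (13), CCOC(=O)C=[N+]=[N-]
Why: This is the palladium-catalysed cross-coupling of an aryl iodide with ethyl diazoacetate with retention of the diazo group (oxidative addition to zerovalent palladium, then silver-assisted C–H arylation of the diazo ester), and the formyl group makes the iodide electron-poor and so favours the oxidative addition.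

Step 9
Reactants: 14 ethyl 2-(2-{[4-(benzyloxy)-3-methoxyphenyl]methoxy}-5-formyl-3-methoxyphenyl)-2-diazoacetate
Product: 16 ethyl 2-[5-(acetoxymethyl)-2-{[4-(benzyloxy)-3-methoxyphenyl]methoxy}-3-methoxyphenyl]-2-diazoacetate, via benzylic alcohol 15 (not isolated)
Conditions: NaBH4, THF–MeOH, 0 °C; then Ac2O, pyridine, DMAP (cat.), rt
Reagents that add atoms: acetic anhydride, CC(=O)OC(C)=O
Why: Borohydride reduces the aromatic aldehyde but not the diazo ester, and DMAP-catalysed acetylation then removes the O–H bond that would intercept the rhodium carbene, as well as the formyl group that would make the ring oxygen a good leaving group during the base treatment of step 10.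

Step 10
Reactants: 16 ethyl 2-[5-(acetoxymethyl)-2-{[4-(benzyloxy)-3-methoxyphenyl]methoxy}-3-methoxyphenyl]-2-diazoacetate
Product: 18 ethyl (2S,3S)-2-[4-(benzyloxy)-3-methoxyphenyl]-5-(hydroxymethyl)-7-methoxy-2,3-dihydro-1-benzofuran-3-carboxylate (trans), via cis insertion ester 17 (not isolated)
Conditions: Rh2(R-PTTL)4 {dirhodium tetrakis[N-phthaloyl-(R)-tert-leucinate]} (1 mol%), toluene, −60 °C; then NaOEt (0.3 equiv), EtOH, 0 °C → rt
Reagents that add atoms: none
Why: Intramolecular 1,5 C–H insertion of the donor/acceptor carbene of divalent rhodium into the benzylic C–H bond next to the ether oxygen should give the cis ester with C-2 set by the chiral carboxylate catalyst, after which catalytic ethoxide removes the acetate by transesterification and epimerises C-3 through the ester enolate to the more stable trans isomer.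

Step 11
Reactants: 18 ethyl (2S,3S)-2-[4-(benzyloxy)-3-methoxyphenyl]-5-(hydroxymethyl)-7-methoxy-2,3-dihydro-1-benzofuran-3-carboxylate
Product: 19 {(2S,3R)-2-[4-(benzyloxy)-3-methoxyphenyl]-7-methoxy-2,3-dihydro-1-benzofuran-3,5-diyl}dimethanol
Conditions: i-Bu2AlH (DIBAL-H, excess), CH2Cl2, −78 → 0 °C; aqueous potassium sodium tartrate
Reagents that add atoms: none
Why: Hydride reduction of the ester to the primary alcohol with i-Bu2AlH is non-basic, so C-3 cannot epimerise or ring-open, and the benzyl ethers are inert.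

Step 12
Reactants: 19 {(2S,3R)-2-[4-(benzyloxy)-3-methoxyphenyl]-7-methoxy-2,3-dihydro-1-benzofuran-3,5-diyl}dimethanol
Product: 20 {(2S,3R)-2-[4-(benzyloxy)-3-methoxyphenyl]-5-(bromomethyl)-7-methoxy-2,3-dihydro-1-benzofuran-3-yl}methanol
Conditions: NBS, Me2S, CH2Cl2, −20 → 0 °C; used at once without chromatography
Reagents that add atoms: N-bromosuccinimide, O=C1CCC(=O)N1Br
Why: In the Corey–Kim halogenation the bromosulfonium reagent turns only the benzylic alcohol into the bromide through its alkoxysulfonium salt, whereas the salt of the saturated primary alcohol is not displaced and returns the alcohol on work-up.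

Step 13
Reactants: 9 methyl (3S,4R)-4-[(R)-benzyloxy(3-methoxy-4-pivaloyloxyphenyl)methyl]-2-oxooxolane-3-carboxylate; 20 {(2S,3R)-2-[4-(benzyloxy)-3-methoxyphenyl]-5-(bromomethyl)-7-methoxy-2,3-dihydro-1-benzofuran-3-yl}methanol
Product: 21 methyl (3R,4R)-4-[(R)-benzyloxy(3-methoxy-4-pivaloyloxyphenyl)methyl]-3-({(2S,3R)-2-[4-(benzyloxy)-3-methoxyphenyl]-3-(hydroxymethyl)-7-methoxy-2,3-dihydro-1-benzofuran-5-yl}methyl)-2-oxooxolane-3-carboxylate
Conditions: Cs2CO3 (1.2 equiv), DMF, 0 °C → rt
Reagents that add atoms: none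
Why: C-alkylation of the malonate-type α-methoxycarbonyl lactone with a reactive benzylic bromide needs only carbonate base, which leaves the primary alcohol of 20 un-ionised; the electrophile should enter anti to the C-β substituent, but this quaternary centre is only temporary.

Step 14
Reactants: 21 methyl (3R,4R)-4-[(R)-benzyloxy(3-methoxy-4-pivaloyloxyphenyl)methyl]-3-({(2S,3R)-2-[4-(benzyloxy)-3-methoxyphenyl]-3-(hydroxymethyl)-7-methoxy-2,3-dihydro-1-benzofuran-5-yl}methyl)-2-oxooxolane-3-carboxylate
Product: 22 (3R,4R)-4-[(R)-benzyloxy(3-methoxy-4-pivaloyloxyphenyl)methyl]-3-({(2S,3R)-2-[4-(benzyloxy)-3-methoxyphenyl]-3-(hydroxymethyl)-7-methoxy-2,3-dihydro-1-benzofuran-5-yl}methyl)oxolan-2-one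
Conditions: LiCl (3 equiv), H2O (2 equiv), DMSO, 135 °C
Reagents that add atoms: none
Why: In the Krapcho demethoxycarbonylation chloride demethylates the ester, CO2 is lost and the lactone enolate is protonated; the thermodynamic preference should give the 3,4-trans lactone under neutral conditions that spare pivalate and ethers.

Step 15
Reactants: 22 (3R,4R)-4-[(R)-benzyloxy(3-methoxy-4-pivaloyloxyphenyl)methyl]-3-({(2S,3R)-2-[4-(benzyloxy)-3-methoxyphenyl]-3-(hydroxymethyl)-7-methoxy-2,3-dihydro-1-benzofuran-5-yl}methyl)oxolan-2-one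
Product: 23 (3R,4R)-4-[(R)-benzyloxy(4-hydroxy-3-methoxyphenyl)methyl]-3-({(2S,3R)-2-[4-(benzyloxy)-3-methoxyphenyl]-3-(hydroxymethyl)-7-methoxy-2,3-dihydro-1-benzofuran-5-yl}methyl)oxolan-2-one
Conditions: K2CO3 (cat.), MeOH–THF, rt; AcOH quench
Reagents that add atoms: none
Why: Base-catalysed methanolysis removes the activated aryl ester while the carbinol is still a benzyl ether, so the lactone cannot migrate to the carbinol oxygen, and any methanolysed lactone recloses on the acidic quench to the stable trans isomer.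

Step 16
Reactants: 23 (3R,4R)-4-[(R)-benzyloxy(4-hydroxy-3-methoxyphenyl)methyl]-3-({(2S,3R)-2-[4-(benzyloxy)-3-methoxyphenyl]-3-(hydroxymethyl)-7-methoxy-2,3-dihydro-1-benzofuran-5-yl}methyl)oxolan-2-one
Product: 24 (3R,4R)-4-[(R)-hydroxy(4-hydroxy-3-methoxyphenyl)methyl]-3-({(2S,3R)-2-(4-hydroxy-3-methoxyphenyl)-3-(hydroxymethyl)-7-methoxy-2,3-dihydro-1-benzofuran-5-yl}methyl)oxolan-2-one (target)
Conditions: H2 (1 atm), 10% Pd/C, EtOAc–EtOH, rt
Reagents that add atoms: none
Why: Catalytic hydrogenolysis under neutral conditions should cleave the aryl benzyl ether and the unhindered primary benzyl C–O bond of the dibenzylic ether, sparing the more hindered secondary benzylic C–O bond, the lactone and ring C, so the acid- and base-sensitive p-hydroxybenzylic alcohol is exposed only at the end.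

**Compound list**

1 | coniferyl aldehyde, (E)-3-(4-hydroxy-3-methoxyphenyl)prop-2-enal | COc1cc(/C=C/C=O)ccc1O | starting material
2 | (E)-2-methoxy-4-(3-oxoprop-1-en-1-yl)phenyl pivalate | COc1cc(/C=C/C=O)ccc1OC(=O)C(C)(C)C | intermediate
3 | (E)-4-(3-hydroxyprop-1-en-1-yl)-2-methoxyphenyl pivalate | COc1cc(/C=C/CO)ccc1OC(=O)C(C)(C)C | intermediate
4 | methyl malonyl chloride | COC(=O)CC(=O)Cl | starting material
5 | (E)-3-(3-methoxy-4-pivaloyloxyphenyl)allyl methyl malonate | COC(=O)CC(=O)OC/C=C/c1ccc(OC(=O)C(C)(C)C)c(OC)c1 | intermediate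
6 | 4-acetamidobenzenesulfonyl azide | CC(=O)Nc1ccc(cc1)S(=O)(=O)N=[N+]=[N-] | starting material
7 | (E)-3-(3-methoxy-4-pivaloyloxyphenyl)allyl methyl 2-diazomalonate | COC(=O)C(=[N+]=[N-])C(=O)OC/C=C/c1ccc(OC(=O)C(C)(C)C)c(OC)c1 | intermediate
8 | methyl (1S,5R,6S)-6-(3-methoxy-4-pivaloyloxyphenyl)-2-oxo-3-oxabicyclo[3.1.0]hexane-1-carboxylate, aryl exo | O=C1OC[C@@H]2[C@@H](c3ccc(OC(=O)C(C)(C)C)c(OC)c3)[C@]12C(=O)OC | intermediate
9 | methyl (3S,4R)-4-[(R)-benzyloxy(3-methoxy-4-pivaloyloxyphenyl)methyl]-2-oxooxolane-3-carboxylate (C-3 epimerisable, trans isomer drawn) | COC(=O)[C@H]1C(=O)OC[C@@H]1[C@@H](OCc1ccccc1)c1ccc(OC(=O)C(C)(C)C)c(OC)c1 | intermediate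
10 | 5-iodovanillin, 4-hydroxy-3-iodo-5-methoxybenzaldehyde | COc1cc(C=O)cc(I)c1O | starting material
11 | 4-(benzyloxy)-3-methoxybenzyl alcohol | COc1cc(CO)ccc1OCc1ccccc1 | starting material
12 | 4-{[4-(benzyloxy)-3-methoxyphenyl]methoxy}-3-iodo-5-methoxybenzaldehyde | COc1cc(C=O)cc(I)c1OCc1ccc(OCc2ccccc2)c(OC)c1 | intermediate
13 | ethyl diazoacetate | CCOC(=O)C=[N+]=[N-] | starting material
14 | ethyl 2-(2-{[4-(benzyloxy)-3-methoxyphenyl]methoxy}-5-formyl-3-methoxyphenyl)-2-diazoacetate | CCOC(=O)C(=[N+]=[N-])c1cc(C=O)cc(OC)c1OCc1ccc(OCc2ccccc2)c(OC)c1 | intermediate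
15 | ethyl 2-[2-{[4-(benzyloxy)-3-methoxyphenyl]methoxy}-5-(hydroxymethyl)-3-methoxyphenyl]-2-diazoacetate | CCOC(=O)C(=[N+]=[N-])c1cc(CO)cc(OC)c1OCc1ccc(OCc2ccccc2)c(OC)c1 | intermediate (not isolated)
16 | ethyl 2-[5-(acetoxymethyl)-2-{[4-(benzyloxy)-3-methoxyphenyl]methoxy}-3-methoxyphenyl]-2-diazoacetate | CCOC(=O)C(=[N+]=[N-])c1cc(COC(C)=O)cc(OC)c1OCc1ccc(OCc2ccccc2)c(OC)c1 | intermediate
17 | ethyl (2S,3R)-5-(acetoxymethyl)-2-[4-(benzyloxy)-3-methoxyphenyl]-7-methoxy-2,3-dihydro-1-benzofuran-3-carboxylate (cis) | COc1cc([C@H]2Oc3c(OC)cc(COC(C)=O)cc3[C@H]2C(=O)OCC)ccc1OCc1ccccc1 | intermediate (not isolated)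
18 | ethyl (2S,3S)-2-[4-(benzyloxy)-3-methoxyphenyl]-5-(hydroxymethyl)-7-methoxy-2,3-dihydro-1-benzofuran-3-carboxylate (trans) | COc1cc([C@H]2Oc3c(OC)cc(CO)cc3[C@@H]2C(=O)OCC)ccc1OCc1ccccc1 | intermediate
19 | {(2S,3R)-2-[4-(benzyloxy)-3-methoxyphenyl]-7-methoxy-2,3-dihydro-1-benzofuran-3,5-diyl}dimethanol | COc1cc([C@H]2Oc3c(OC)cc(CO)cc3[C@@H]2CO)ccc1OCc1ccccc1 | intermediate
20 | {(2S,3R)-2-[4-(benzyloxy)-3-methoxyphenyl]-5-(bromomethyl)-7-methoxy-2,3-dihydro-1-benzofuran-3-yl}methanol | COc1cc([C@H]2Oc3c(OC)cc(CBr)cc3[C@@H]2CO)ccc1OCc1ccccc1 | intermediate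
21 | methyl (3R,4R)-4-[(R)-benzyloxy(3-methoxy-4-pivaloyloxyphenyl)methyl]-3-({(2S,3R)-2-[4-(benzyloxy)-3-methoxyphenyl]-3-(hydroxymethyl)-7-methoxy-2,3-dihydro-1-benzofuran-5-yl}methyl)-2-oxooxolane-3-carboxylate | COc1cc([C@H]2Oc3c(OC)cc(C[C@@]4(C(=O)OC)C(=O)OC[C@@H]4[C@@H](OCc4ccccc4)c4ccc(OC(=O)C(C)(C)C)c(OC)c4)cc3[C@@H]2CO)ccc1OCc1ccccc1 | intermediate
22 | (3R,4R)-4-[(R)-benzyloxy(3-methoxy-4-pivaloyloxyphenyl)methyl]-3-({(2S,3R)-2-[4-(benzyloxy)-3-methoxyphenyl]-3-(hydroxymethyl)-7-methoxy-2,3-dihydro-1-benzofuran-5-yl}methyl)oxolan-2-one | COc1cc([C@H]2Oc3c(OC)cc(C[C@H]4C(=O)OC[C@@H]4[C@@H](OCc4ccccc4)c4ccc(OC(=O)C(C)(C)C)c(OC)c4)cc3[C@@H]2CO)ccc1OCc1ccccc1 | intermediate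
23 | (3R,4R)-4-[(R)-benzyloxy(4-hydroxy-3-methoxyphenyl)methyl]-3-({(2S,3R)-2-[4-(benzyloxy)-3-methoxyphenyl]-3-(hydroxymethyl)-7-methoxy-2,3-dihydro-1-benzofuran-5-yl}methyl)oxolan-2-one | COc1cc([C@H]2Oc3c(OC)cc(C[C@H]4C(=O)OC[C@@H]4[C@@H](OCc4ccccc4)c4ccc(O)c(OC)c4)cc3[C@@H]2CO)ccc1OCc1ccccc1 | intermediate
24 | (3R,4R)-4-[(R)-hydroxy(4-hydroxy-3-methoxyphenyl)methyl]-3-({(2S,3R)-2-(4-hydroxy-3-methoxyphenyl)-3-(hydroxymethyl)-7-methoxy-2,3-dihydro-1-benzofuran-5-yl}methyl)oxolan-2-one | COc1cc([C@H]2Oc3c(OC)cc(C[C@H]4C(=O)OC[C@@H]4[C@@H](O)c4ccc(O)c(OC)c4)cc3[C@@H]2CO)ccc1O | target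

**Step count**

Total: 16 steps. Longest linear sequence: 10 steps (1 → 24 through steps 1–6 and 13–16; the branch 10 → 24 through steps 7–16 is equally long).

**Steps most likely to fail**

Step 5. The process at risk is weak discrimination of the two alkene faces by the hot acceptor/acceptor copper carbene, together with carbene dimerisation at the temperature the diazomalonate needs. The fallback sets out from 2 and comes back at 8. Aldehyde 2 and dimethyl bromomalonate would be joined by iminium-catalysed Michael-initiated ring closure (α,α-diphenylprolinol trimethylsilyl ether, the antipode that leads to the 2R,3S series, 2,6-lutidine, CH2Cl2, 0 °C). This should give dimethyl (2R,3S)-2-formyl-3-(3-methoxy-4-pivaloyloxyphenyl)cyclopropane-1,1-dicarboxylate F1, in which the amine catalyst and not a metal carbene selects the face. NaBH4 reduction would give dimethyl (2R,3S)-2-(hydroxymethyl)-3-(3-methoxy-4-pivaloyloxyphenyl)cyclopropane-1,1-dicarboxylate F2, which with catalytic TsOH should lactonise onto the cis ester to give 8.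

Step 6. The process at risk is slow bimolecular attack on the pivalate-deactivated cyclopropane, which would let ionisation at the benzylic carbon (loss of inversion) or ester exchange with benzyl alcohol take over. The fallback sets out from 8 and comes back at 9. It separates C–O bond formation from the introduction of the benzyl group. Hydrative opening with the aqua complex Cu(ClO4)2·6H2O and 2,2'-bipyridine in 1,2-dimethoxyethane, where the small nucleophile is delivered from the metal with inversion, should give methyl (3S,4R)-4-[(R)-hydroxy(3-methoxy-4-pivaloyloxyphenyl)methyl]-2-oxooxolane-3-carboxylate F3. Neutral O-benzylation of F3 with 2-benzyloxy-1-methylpyridinium triflate and MgO in PhCF3 at 85 °C then gives 9.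

Step 10. The process at risk is leakage of enantiopurity, either by imperfect selection between the two enantiotopic benzylic hydrogens or by reversible oxa-Michael ring opening of the ester enolate during the base epimerisation. The fallback sets out from 14 and comes back at 19, and it avoids any enolate. Formyl diazo ester 14 would be cyclised with the mirror-image catalyst Rh2(S-PTTL)4 to ethyl (2R,3S)-2-[4-(benzyloxy)-3-methoxyphenyl]-5-formyl-7-methoxy-2,3-dihydro-1-benzofuran-3-carboxylate F4 (cis). Trifluoroacetic acid in CH2Cl2 should then epimerise C-2, not C-3, by reversible ionisation of the benzylic C–O bond to the p-alkoxybenzyl cation, giving ethyl (2S,3S)-2-[4-(benzyloxy)-3-methoxyphenyl]-5-formyl-7-methoxy-2,3-dihydro-1-benzofuran-3-carboxylate F5 (trans). i-Bu2AlH reduces its ester and aldehyde together to 19.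

**Further compounds**

F1 | step 5 | dimethyl (2R,3S)-2-formyl-3-(3-methoxy-4-pivaloyloxyphenyl)cyclopropane-1,1-dicarboxylate | O=C[C@@H]1[C@@H](c2ccc(OC(=O)C(C)(C)C)c(OC)c2)C1(C(=O)OC)C(=O)OC
F2 | step 5 | dimethyl (2R,3S)-2-(hydroxymethyl)-3-(3-methoxy-4-pivaloyloxyphenyl)cyclopropane-1,1-dicarboxylate | OC[C@@H]1[C@@H](c2ccc(OC(=O)C(C)(C)C)c(OC)c2)C1(C(=O)OC)C(=O)OC
F3 | step 6 | methyl (3S,4R)-4-[(R)-hydroxy(3-methoxy-4-pivaloyloxyphenyl)methyl]-2-oxooxolane-3-carboxylate | COC(=O)[C@H]1C(=O)OC[C@@H]1[C@@H](O)c1ccc(OC(=O)C(C)(C)C)c(OC)c1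
F4 | step 10 | ethyl (2R,3S)-2-[4-(benzyloxy)-3-methoxyphenyl]-5-formyl-7-methoxy-2,3-dihydro-1-benzofuran-3-carboxylate (cis) | COc1cc([C@@H]2Oc3c(OC)cc(C=O)cc3[C@@H]2C(=O)OCC)ccc1OCc1ccccc1
F5 | step 10 | ethyl (2S,3S)-2-[4-(benzyloxy)-3-methoxyphenyl]-5-formyl-7-methoxy-2,3-dihydro-1-benzofuran-3-carboxylate (trans) | COc1cc([C@H]2Oc3c(OC)cc(C=O)cc3[C@@H]2C(=O)OCC)ccc1OCc1ccccc1
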